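**Plan**
1. Locants (tricyclo[5.4.0.0^2,8]undecane numbering, used for all intermediates): cyclobutane C1–C2–C8–C7; enone bridge C11(=O)–C10=C9(CH3) between C1 and C8; bridge C3–C4–C5(O)–C6(CH3)(C12H2O) between C2 and C7.
2. Retrosynthetic cuts, in order: both angelate C–O bonds; C5–O (back to a C4=C5 alkene) and C9–CH3 (back to the saturated C11 ketone); C2–CH3 together with C1–C7 (methyl cuprate on a C1=C2 enone, the C1 enolate displacing a C7 mesylate); C4=C5 (metathesis); C2–C3 (allyl Grignard with enone transposition); C7–C8 (aldol); the C6 centre (1,2-shift in an epoxy silyl ether).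
3. Feature used: C2 is a quaternary, methyl-bearing carbon β to the C11 carbonyl, C1 is the α-carbon, and C7 sits on the neighbouring ring carbon C8, 1,3 to C1; conjugate methylation at C2 therefore creates at C1 exactly the enolate that closes the four-membered ring C1–C2–C8–C7 and turns the cyclohexanone into the bicyclo[3.1.1]heptanone.
4. Forward order of rings: cyclohexenone (bought) → seven-membered ring C2…C8 by metathesis (closed first, so that it holds C7 in place) → cyclobutane by the cuprate-triggered closure → C9-methyl enone → C5 hydroxyl → diester.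
5. Stereochemistry: C6 from a Sharpless epoxidation relayed by an invertive 1,2-shift; C7 and C8 from a syn-selective titanium aldol; C2 from cuprate attack anti to C7; C1 and C7 from the ring closure (inversion at C7); C5 from epoxidation anti to C12H2OTBS and hydride opening at C4.

Key step: step 9

Remark: C6 carries three substituents of similar size, so no facial preference of the aldehyde is counted on in step 5; both syn adducts are expected and 9 is taken on after chromatography. TBS = tert-butyldimethylsilyl.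

**Route**

Step 1
Reactants: 1 (2E)-3-methylpent-2-en-4-yn-1-ol
Product: 2 (2E)-3-methylpenta-2,4-dien-1-ol
Conditions: H2 (1 atm), Pd/CaCO3–Pb(OAc)2 (Lindlar catalyst), quinoline, EtOAc, 0 °C
Reagents that add atoms: none
Why: Lindlar semihydrogenation stops the terminal alkyne at the vinyl stage on the poisoned palladium surface and leaves the trisubstituted (E)-alkene and its geometry untouched.

Step 2
Reactants: 2 (2E)-3-methylpenta-2,4-dien-1-ol
Product: 3 [(2R,3R)-3-ethenyl-3-methyloxiran-2-yl]methanol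
Conditions: Ti(OiPr)4 (10 mol%), D-(−)-diethyl tartrate (12 mol%), t-BuOOH, 4 Å MS, CH2Cl2, −20 °C
Reagents that add atoms: tert-butyl hydroperoxide, CC(C)(C)OO
Why: The Sharpless asymmetric epoxidation acts only on the alkene of the allylic alcohol (the distal vinyl group has no directing hydroxyl), and the D-(−)-tartrate ligand should deliver oxygen to the face that gives the (2R,3R)-epoxide, the mirror image of the (2S,3S) sense that (E)-3-methylalk-2-en-1-ols show with the L-(+)-ligand.

Step 3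
Reactants: 3 [(2R,3R)-3-ethenyl-3-methyloxiran-2-yl]methanol
Product: 4 tert-butyl{[(2R,3R)-3-ethenyl-3-methyloxiran-2-yl]methoxy}dimethylsilane
Conditions: TBSCl, imidazole, CH2Cl2, 0 °C
Reagents that add atoms: tert-butyl(chloro)dimethylsilane, CC(C)(C)[Si](C)(C)Cl
Why: Imidazole-mediated silylation of a primary alcohol is routine, and the silyl ether is what lets the CH2OSi group act as the migrating group in step 4.

Step 4
Reactants: 4 tert-butyl{[(2R,3R)-3-ethenyl-3-methyloxiran-2-yl]methoxy}dimethylsilane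
Product: 5 (2R)-2-methyl-2-(TBSOCH2)but-3-enal
Conditions: MeAl(OC6H2-4-Br-2,6-tBu2)2 (20 mol%), CH2Cl2, −78 → −40 °C
Reagents that add atoms: none
Why: In this Lewis-acid-promoted rearrangement of a 2,3-epoxy silyl ether to a β-siloxy aldehyde (semipinacol type) the bulky aluminium phenoxide opens the epoxide at the tertiary allylic carbon and the CH2OTBS group shifts to it anti to the leaving oxygen, so this carbon is inverted and becomes the (R)-configured quaternary centre (later C6), which cannot epimerise because the aldehyde has no α-hydrogen.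

Step 5
Reactants: 6 3-ethoxycyclohex-2-en-1-one; 5 (2R)-2-methyl-2-(TBSOCH2)but-3-enal
Product: 9 (6S)-6-[(1S,2R)-1-hydroxy-2-methyl-2-(TBSOCH2)but-3-en-1-yl]-3-ethoxycyclohex-2-en-1-one, via lithium dienolate 7 (not isolated), via titanium dienolate 8 (not isolated)
Conditions: LiN(iPr)2, THF, −78 °C; ClTi(OiPr)3, −78 → −40 °C; then 5, −78 → −40 °C
Reagents that add atoms: none
Why: Kinetic α′-deprotonation of the vinylogous ester and aldol addition of the triisopropoxytitanium enolate, which for cyclic (E)-enolates favours the syn adduct where the lithium enolate does not, set C7 and C8 syn to each other, while the configuration relative to the pre-formed C6 is not expected to be controlled, so the (6S,1′S,2′R) isomer is separated from the other syn adduct by chromatography.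

Step 6
Reactants: 9 (6S)-6-[(1S,2R)-1-hydroxy-2-methyl-2-(TBSOCH2)but-3-en-1-yl]-3-ethoxycyclohex-2-en-1-one; 10 allylmagnesium bromide
Product: 12 (4R)-4-[(1S,2R)-1-hydroxy-2-methyl-2-(TBSOCH2)but-3-en-1-yl]-3-(prop-2-en-1-yl)cyclohex-2-en-1-one, via tertiary carbinol 11 (not isolated)
Conditions: 10 (3 equiv), THF, −78 → 0 °C; then 1 M HCl, THF, 0 °C
Reagents that add atoms: water, O
Why: In this Stork–Danheiser transposition the Grignard reagent adds 1,2 to the vinylogous ester carbonyl (one further equivalent is consumed by the free hydroxyl) and brief cold acid hydrolyses the enol ether with loss of the tertiary hydroxyl to give the 3-allyl enone, leaving C6, C7 and C8 untouched.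

Step 7
Reactants: 12 (4R)-4-[(1S,2R)-1-hydroxy-2-methyl-2-(TBSOCH2)but-3-en-1-yl]-3-(prop-2-en-1-yl)cyclohex-2-en-1-one
Product: 13 (4aR,5S,6R)-5-hydroxy-6-methyl-6-(TBSOCH2)-3,4,4a,5,6,9-hexahydro-2H-benzo[7]annulen-2-one
Conditions: second-generation Grubbs catalyst RuCl2(=CHPh)(H2IMes)(PCy3) (5 mol%), 1,4-benzoquinone (10 mol%), CH2Cl2 (5 mM), 40 °C
Reagents that add atoms: none
Why: Ring-closing metathesis of the allyl and vinyl groups forms the seven-membered ring C2–C3–C4=C5–C6–C7–C8 with a (Z)-alkene enforced by ring size, the electron-poor trisubstituted enone alkene stays out of the reaction, and benzoquinone suppresses ruthenium hydride isomerisation of the skipped diene.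

Step 8
Reactants: 13 (4aR,5S,6R)-5-hydroxy-6-methyl-6-(TBSOCH2)-3,4,4a,5,6,9-hexahydro-2H-benzo[7]annulen-2-one
Product: 14 (4aR,5S,6R)-6-methyl-2-oxo-6-(TBSOCH2)-3,4,4a,5,6,9-hexahydro-2H-benzo[7]annulen-5-yl methanesulfonate
Conditions: MsCl, Et3N, CH2Cl2, −20 °C
Reagents that add atoms: methanesulfonyl chloride, CS(=O)(=O)Cl
Why: Mesylation through sulfene is fast even for a hindered secondary alcohol, goes with retention at C7, and is kept cold and short to avoid vinylogous β-elimination.

Step 9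
Reactants: 14 (4aR,5S,6R)-6-methyl-2-oxo-6-(TBSOCH2)-3,4,4a,5,6,9-hexahydro-2H-benzo[7]annulen-5-yl methanesulfonate
Product: 16 (1R,2R,6S,7S,8S)-2,6-dimethyl-6-(TBSOCH2)tricyclo[5.4.0.0^2,8]undec-4-en-11-one, via lithium enolate 15 (not isolated)
Conditions: Me2CuLi (2.5 equiv), Et2O, −78 → 0 °C; then HMPA/THF, 0 → 40 °C
Reagents that add atoms: lithium dimethylcuprate, [Li+].C[Cu-]C
Why: Me2CuLi transfers methyl to the ring-fusion β-carbon C2 of the enone, and the lithium enolate 15, formed regiospecifically at C1, attacks C7 from the rear of the C–OMs bond once HMPA is added and the mixture is warmed, so that C2–CH3 and C1–C7 are made in one flask (Michael-initiated ring closure). The closest known reactions are the cis-selective conjugate addition of Gilman reagents to octalone-type enones and the closure of cyclobutanes in bridged sesquiterpene ketones by intramolecular alkylation of a ketone enolate with a 1,3-related sulfonate. The cyclobutane C1–C2–C8–C7 closes in the 4-exo-tet mode and converts the cyclohexanone into the bicyclo[3.1.1]heptan-2-one. C2 is set by axial attack of the cuprate anti to the C8–C7 bond (cis ring fusion, methyl trans to C7, the only arrangement in which C1 and C7 can become gauche), C1 is then dictated by the geometry of the one-carbon bridge, and C7 is inverted (SN2) so that its hydrogen ends under the carbonyl bridge. The step needs C- rather than O-alkylation, no enolate equilibration to C10 and no elimination: O-alkylation would give a bridgehead enol ether (Bredt's rule), no proton source is present, and the only β-hydrogen of the mesylate is H8, which no base in the flask can reach. The seven-membered ring closed in step 7 acts as a tether that holds the C7–O bond anti to C1 and spares the closure the gauche clash between the tert-alkyl group on C7 and the C2 substituents that an open side chain would have to pay.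

Step 10
Reactants: 16 (1R,2R,6S,7S,8S)-2,6-dimethyl-6-(TBSOCH2)tricyclo[5.4.0.0^2,8]undec-4-en-11-one
Product: 17 (1R,2R,6S,7S,8S)-2,6-dimethyl-6-(TBSOCH2)tricyclo[5.4.0.0^2,8]undeca-4,9-dien-11-one
Conditions: IBX (2-iodoxybenzoic acid, 2 equiv), DMSO/PhF, 70 °C
Reagents that add atoms: none
Why: IBX dehydrogenates the ketone through its enol, and since C1 is a bridgehead only C10 can enolise, so the C9=C10 enone forms regiospecifically while the isolated alkene and the silyl ether are inert.

Step 11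
Reactants: 17 (1R,2R,6S,7S,8S)-2,6-dimethyl-6-(TBSOCH2)tricyclo[5.4.0.0^2,8]undeca-4,9-dien-11-one
Product: 18 (1R,2R,6S,7S,8S,9S)-2,6,9-trimethyl-6-(TBSOCH2)-11-(trimethylsilyloxy)tricyclo[5.4.0.0^2,8]undeca-4,10-diene
Conditions: Me2CuLi, Me3SiCl, THF/Et2O, −78 °C; Et3N, pentane work-up
Reagents that add atoms: lithium dimethylcuprate, [Li+].C[Cu-]C; chlorotrimethylsilane, C[Si](C)(C)Cl
Why: The Gilman reagent adds to C9 from the face of the small C7–H bridge (the C2 methyl group covers the other face) and Me3SiCl traps the C10=C11 enolate as its silyl ether, the C9 configuration set here being lost again in step 12.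

Step 12
Reactants: 18 (1R,2R,6S,7S,8S,9S)-2,6,9-trimethyl-6-(TBSOCH2)-11-(trimethylsilyloxy)tricyclo[5.4.0.0^2,8]undeca-4,10-diene
Product: 20 (1R,2R,6S,7S,8R)-2,6,9-trimethyl-6-(TBSOCH2)tricyclo[5.4.0.0^2,8]undeca-4,9-dien-11-one, via bromo ketone 19 (not isolated)
Conditions: N-bromosuccinimide, THF, −78 → 0 °C; then Li2CO3, LiBr, DMF, 110 °C
Reagents that add atoms: none
Why: Bromination of the silyl enol ether on the open face puts bromine on C10 anti to the C9–H bond, the geometry needed for base-induced anti (E2) dehydrobromination to the β-methyl enone, whereas syn-elimination methods (palladium enolate, selenoxide) would need the reagent on the face covered by the C2 methyl group.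

Step 13
Reactants: 20 (1R,2R,6S,7S,8R)-2,6,9-trimethyl-6-(TBSOCH2)tricyclo[5.4.0.0^2,8]undeca-4,9-dien-11-one
Product: 21 (1R,2R,4R,5S,6S,7S,8R)-4,5-epoxy-2,6,9-trimethyl-6-(TBSOCH2)tricyclo[5.4.0.0^2,8]undec-9-en-11-one
Conditions: mCPBA, CH2Cl2, 0 °C
Reagents that add atoms: 3-chloroperoxybenzoic acid, OOC(=O)c1cccc(Cl)c1
Why: The Prilezhaev epoxidation takes place only at the isolated C4=C5 alkene (the enone is electron-poor) and should occur on the face flanked by the C6 methyl group, away from the bulkier C6–CH2OTBS group, which puts the oxygen on the side of C5 required in the target.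

Step 14
Reactants: 21 (1R,2R,4R,5S,6S,7S,8R)-4,5-epoxy-2,6,9-trimethyl-6-(TBSOCH2)tricyclo[5.4.0.0^2,8]undec-9-en-11-one
Product: 22 (1R,2R,5R,6S,7S,8R,11R)-2,6,9-trimethyl-6-(TBSOCH2)tricyclo[5.4.0.0^2,8]undec-9-ene-5,11-diol
Conditions: LiAlH4, THF, 0 → 60 °C
Reagents that add atoms: none
Why: Hydride opens the epoxide by SN2 attack at C4, the carbon remote from the quaternary C6, so the C5–O bond keeps its configuration, and the enone is reduced 1,2 at the same time to an allylic alcohol whose configuration (hydride from the open face) is of no consequence.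

Step 15
Reactants: 22 (1R,2R,5R,6S,7S,8R,11R)-2,6,9-trimethyl-6-(TBSOCH2)tricyclo[5.4.0.0^2,8]undec-9-ene-5,11-diol
Product: 23 (1R,2R,5R,6S,7S,8R)-5-hydroxy-2,6,9-trimethyl-6-(TBSOCH2)tricyclo[5.4.0.0^2,8]undec-9-en-11-one
Conditions: MnO2 (excess), CH2Cl2, 25 °C
Reagents that add atoms: none
Why: MnO2 oxidises allylic alcohols selectively, so C11 returns to the enone while the saturated secondary C5 hydroxyl stays.

Step 16
Reactants: 23 (1R,2R,5R,6S,7S,8R)-5-hydroxy-2,6,9-trimethyl-6-(TBSOCH2)tricyclo[5.4.0.0^2,8]undec-9-en-11-one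
Product: 24 (1R,2R,5R,6S,7S,8R)-5-hydroxy-6-(hydroxymethyl)-2,6,9-trimethyltricyclo[5.4.0.0^2,8]undec-9-en-11-one
Conditions: Bu4NF, THF, 0 → 25 °C
Reagents that add atoms: none
Why: Fluoride cleaves the Si–O bond and frees the primary hydroxyl, and no base-sensitive stereocentre is present because the only carbon α to the ketone is the bridgehead C1.

Step 17
Reactants: 24 (1R,2R,5R,6S,7S,8R)-5-hydroxy-6-(hydroxymethyl)-2,6,9-trimethyltricyclo[5.4.0.0^2,8]undec-9-en-11-one; 25 angelic acid
Product: 27 CNP0240716.2 (the 5,12-bis-angelate of 24), via mixed anhydride 26 (not isolated)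
Conditions: 25 (5 equiv), 2,4,6-Cl3C6H2COCl, Et3N, toluene, 25 °C; then 24, 80 °C
Reagents that add atoms: none
Why: Yamaguchi-type esterification through the mixed anhydride of angelic acid, run without DMAP so that the (Z)-alkene is not isomerised to the tiglate, should acylate both the primary C12 hydroxyl and the hindered secondary C5 hydroxyl.

**Compound list**
1 | (2E)-3-methylpent-2-en-4-yn-1-ol | OC/C=C(\C)C#C | starting material
2 | (2E)-3-methylpenta-2,4-dien-1-ol | OC/C=C(\C)C=C | intermediate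
3 | [(2R,3R)-3-ethenyl-3-methyloxiran-2-yl]methanol | OC[C@H]1O[C@]1(C)C=C | intermediate
4 | tert-butyl{[(2R,3R)-3-ethenyl-3-methyloxiran-2-yl]methoxy}dimethylsilane | CC(C)(C)[Si](C)(C)OC[C@H]1O[C@]1(C)C=C | intermediate
5 | (2R)-2-({[tert-butyl(dimethyl)silyl]oxy}methyl)-2-methylbut-3-enal | O=C[C@@](C)(CO[Si](C)(C)C(C)(C)C)C=C | intermediate
6 | 3-ethoxycyclohex-2-en-1-one | CCOC1=CC(=O)CCC1 | starting material
7 | lithium 5-ethoxycyclohexa-1,5-dien-1-olate (not isolated) | CCOC1=CC(O[Li])=CCC1 | intermediate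
8 | [(5-ethoxycyclohexa-1,5-dien-1-yl)oxy]tri(propan-2-yloxy)titanium (not isolated) | CCOC1=CC(O[Ti](OC(C)C)(OC(C)C)OC(C)C)=CCC1 | intermediate
9 | (6S)-6-[(1S,2R)-2-({[tert-butyl(dimethyl)silyl]oxy}methyl)-1-hydroxy-2-methylbut-3-en-1-yl]-3-ethoxycyclohex-2-en-1-one | CCOC1=CC(=O)[C@@H](CC1)[C@H](O)[C@@](C)(CO[Si](C)(C)C(C)(C)C)C=C | intermediate
10 | allylmagnesium bromide | C=CC[Mg]Br | starting material
11 | (6S)-6-[(1S,2R)-2-({[tert-butyl(dimethyl)silyl]oxy}methyl)-1-hydroxy-2-methylbut-3-en-1-yl]-3-ethoxy-1-(prop-2-en-1-yl)cyclohex-2-en-1-ol, both C1 epimers, present as magnesium alkoxide (not isolated) | CCOC1=CC(O)(CC=C)[C@@H](CC1)[C@H](O)[C@@](C)(CO[Si](C)(C)C(C)(C)C)C=C | intermediate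
12 | (4R)-4-[(1S,2R)-2-({[tert-butyl(dimethyl)silyl]oxy}methyl)-1-hydroxy-2-methylbut-3-en-1-yl]-3-(prop-2-en-1-yl)cyclohex-2-en-1-one | C=CCC1=CC(=O)CC[C@H]1[C@H](O)[C@@](C)(CO[Si](C)(C)C(C)(C)C)C=C | intermediate
13 | (4aR,5S,6R)-6-({[tert-butyl(dimethyl)silyl]oxy}methyl)-5-hydroxy-6-methyl-3,4,4a,5,6,9-hexahydro-2H-benzo[7]annulen-2-one | O=C1C=C2CC=C[C@](C)(CO[Si](C)(C)C(C)(C)C)[C@@H](O)[C@@H]2CC1 | intermediate
14 | (4aR,5S,6R)-6-({[tert-butyl(dimethyl)silyl]oxy}methyl)-6-methyl-2-oxo-3,4,4a,5,6,9-hexahydro-2H-benzo[7]annulen-5-yl methanesulfonate | O=C1C=C2CC=C[C@](C)(CO[Si](C)(C)C(C)(C)C)[C@@H](OS(C)(=O)=O)[C@@H]2CC1 | intermediate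
15 | lithium C1=C11 enolate of the C2-methylated, cis-fused ketone from 14, C2 methyl trans to C7, (4aR,5S,6R,9aR), mesylate retained (not isolated) | [Li]OC1=C[C@]2(C)CC=C[C@](C)(CO[Si](C)(C)C(C)(C)C)[C@@H](OS(C)(=O)=O)[C@@H]2CC1 | intermediate
16 | (1R,2R,6S,7S,8S)-6-({[tert-butyl(dimethyl)silyl]oxy}methyl)-2,6-dimethyltricyclo[5.4.0.0^2,8]undec-4-en-11-one | CC(C)(C)[Si](C)(C)OC[C@]1(C)[C@@H]2[C@H]3C(=O)CC[C@@H]2[C@@]3(C)CC=C1 | intermediate
17 | (1R,2R,6S,7S,8S)-6-({[tert-butyl(dimethyl)silyl]oxy}methyl)-2,6-dimethyltricyclo[5.4.0.0^2,8]undeca-4,9-dien-11-one | CC(C)(C)[Si](C)(C)OC[C@]1(C)[C@@H]2[C@H]3C(=O)C=C[C@@H]2[C@@]3(C)CC=C1 | intermediate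
18 | (1R,2R,6S,7S,8S,9S)-6-({[tert-butyl(dimethyl)silyl]oxy}methyl)-2,6,9-trimethyl-11-(trimethylsilyloxy)tricyclo[5.4.0.0^2,8]undeca-4,10-diene | CC(C)(C)[Si](C)(C)OC[C@]1(C)[C@@H]2[C@H]3C(O[Si](C)(C)C)=C[C@@H](C)[C@@H]2[C@@]3(C)CC=C1 | intermediate
19 | (1R,2R,6S,7S,8R,9S,10S)-10-bromo-6-({[tert-butyl(dimethyl)silyl]oxy}methyl)-2,6,9-trimethyltricyclo[5.4.0.0^2,8]undec-4-en-11-one (not isolated) | CC(C)(C)[Si](C)(C)OC[C@]1(C)[C@@H]2[C@H]3C(=O)[C@@H](Br)[C@@H](C)[C@@H]2[C@@]3(C)CC=C1 | intermediate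
20 | (1R,2R,6S,7S,8R)-6-({[tert-butyl(dimethyl)silyl]oxy}methyl)-2,6,9-trimethyltricyclo[5.4.0.0^2,8]undeca-4,9-dien-11-one | CC(C)(C)[Si](C)(C)OC[C@]1(C)[C@@H]2[C@H]3C(=O)C=C(C)[C@@H]2[C@@]3(C)CC=C1 | intermediate
21 | (1R,2R,4R,5S,6S,7S,8R)-6-({[tert-butyl(dimethyl)silyl]oxy}methyl)-4,5-epoxy-2,6,9-trimethyltricyclo[5.4.0.0^2,8]undec-9-en-11-one | CC(C)(C)[Si](C)(C)OC[C@]1(C)[C@@H]2[C@H]3C(=O)C=C(C)[C@@H]2[C@@]3(C)C[C@H]4O[C@@H]14 | intermediate
22 | (1R,2R,5R,6S,7S,8R,11R)-6-({[tert-butyl(dimethyl)silyl]oxy}methyl)-2,6,9-trimethyltricyclo[5.4.0.0^2,8]undec-9-ene-5,11-diol | CC(C)(C)[Si](C)(C)OC[C@]1(C)[C@@H]2[C@H]3[C@H](O)C=C(C)[C@@H]2[C@@]3(C)CC[C@H]1O | intermediate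
23 | (1R,2R,5R,6S,7S,8R)-6-({[tert-butyl(dimethyl)silyl]oxy}methyl)-5-hydroxy-2,6,9-trimethyltricyclo[5.4.0.0^2,8]undec-9-en-11-one | CC(C)(C)[Si](C)(C)OC[C@]1(C)[C@@H]2[C@H]3C(=O)C=C(C)[C@@H]2[C@@]3(C)CC[C@H]1O | intermediate
24 | (1R,2R,5R,6S,7S,8R)-5-hydroxy-6-(hydroxymethyl)-2,6,9-trimethyltricyclo[5.4.0.0^2,8]undec-9-en-11-one | OC[C@]1(C)[C@@H]2[C@H]3C(=O)C=C(C)[C@@H]2[C@@]3(C)CC[C@H]1O | intermediate
25 | angelic acid, (2Z)-2-methylbut-2-enoic acid | C/C=C(/C)C(=O)O | starting material
26 | (2Z)-2-methylbut-2-enoic 2,4,6-trichlorobenzoic anhydride (not isolated) | C/C=C(/C)C(=O)OC(=O)c1c(Cl)cc(Cl)cc1Cl | intermediate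
27 | CNP0240716.2, [(1R,2R,5R,6S,7S,8R)-2,6,9-trimethyl-5-{[(2Z)-2-methylbut-2-enoyl]oxy}-11-oxotricyclo[5.4.0.0^2,8]undec-9-en-6-yl]methyl (2Z)-2-methylbut-2-enoate | C/C=C(/C)C(=O)OC[C@]1(C)[C@@H]2[C@H]3C(=O)C=C(C)[C@@H]2[C@@]3(C)CC[C@H]1OC(=O)/C(C)=C\C | target

**Count**
Total steps: 17. Longest linear sequence: 17 steps (1 → 27); 6, 10 and 25 are bought.

**Steps most likely to fail**

Step 9. The lithium enolate may not displace the hindered secondary mesylate fast enough (a 4-exo-tet substitution next to a quaternary carbon), or methyl transfer to the fully substituted ring-fusion carbon may be slow; either way protonated conjugate adduct or unchanged enone would be recovered. Fallback, setting out from 14 and returning at 16: addition and closure are separated. Me2CuLi with Me3SiCl (silyl-accelerated conjugate addition) converts 14 into the trimethylsilyl enol ether F1, which is isolated. KOtBu in THF/DMSO then cleaves the O–Si bond and releases the potassium enolate F2, a more reactive and still regiodefined nucleophile in a dipolar medium, which should close to 16.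

Step 5. The titanium enolate may add to both faces of the aldehyde without preference, and some anti adduct may form, so that 9 is only one component of a diastereomer mixture. Fallback, setting out from 5 and 6 and returning at 20: the second syn adduct of the same aldol, the (6R,1′R,2′R) isomer F3, is used as well. The carbocyclic core is pseudo-symmetric: reflection through the plane of C2, C7 and C10 exchanges C1 with C8 and C11 with C9, so inverting C7 and C8 relative to C6 only moves the ketone from C11 to C9. F3 is taken through the conditions of steps 6 to 10: allylmagnesium bromide (tertiary carbinol F4, not isolated) and 1 M HCl to the enone F5, metathesis to the bicyclic alcohol F6, mesylation to the mesylate F7, Me2CuLi then HMPA (lithium enolate F8, not isolated) to the C9 ketone F9, and IBX to the C10=C11 enone F10. MeLi with CeCl3 then adds to C9 to give the tertiary allylic alcohol F11, and oxidative 1,3-transposition with pyridinium chlorochromate moves the oxygen to C11 and leaves the methyl group on C9, which is 20.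

Step 13. Poor facial discrimination between the methyl and the CH2OTBS flank of the C4=C5 alkene would give both epoxides and, after step 14, both C5 alcohols. Fallback, setting out from 22 (as its C5 epimer mixture) and returning at 24: C5 is set by hydride delivery instead of by oxygen delivery. Dess–Martin periodinane oxidises both carbinols to the 5,11-dione F12. HF·pyridine removes the silyl group and gives the β-hydroxy ketone F13. Me4NBH(OAc)3 (hydroxyl-directed reduction) binds to the C12 hydroxyl and delivers hydride to C5 from the C12 side, which leaves the C5 oxygen anti to C12 and the enone untouched, and gives 24.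

**Further compounds**
F1 | step 9 | trimethylsilyl enol ether (C11–OSiMe3, C1=C11) of the C2-methylated cis-fused ketone from 14, mesylate retained | C[Si](C)(C)OC1=C[C@]2(C)CC=C[C@](C)(CO[Si](C)(C)C(C)(C)C)[C@@H](OS(C)(=O)=O)[C@@H]2CC1
F2 | step 9 | potassium enolate corresponding to F1 | [K]OC1=C[C@]2(C)CC=C[C@](C)(CO[Si](C)(C)C(C)(C)C)[C@@H](OS(C)(=O)=O)[C@@H]2CC1
F3 | step 5 | (6R)-6-[(1R,2R)-2-({[tert-butyl(dimethyl)silyl]oxy}methyl)-1-hydroxy-2-methylbut-3-en-1-yl]-3-ethoxycyclohex-2-en-1-one | CCOC1=CC(=O)[C@H](CC1)[C@@H](O)[C@@](C)(CO[Si](C)(C)C(C)(C)C)C=C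
F4 | step 5 | 1-allyl carbinol from F3, both C1 epimers | CCOC1=CC(O)(CC=C)[C@H](CC1)[C@@H](O)[C@@](C)(CO[Si](C)(C)C(C)(C)C)C=C
F5 | step 5 | (4S)-4-[(1R,2R)-2-({[tert-butyl(dimethyl)silyl]oxy}methyl)-1-hydroxy-2-methylbut-3-en-1-yl]-3-(prop-2-en-1-yl)cyclohex-2-en-1-one | C=CCC1=CC(=O)CC[C@@H]1[C@@H](O)[C@@](C)(CO[Si](C)(C)C(C)(C)C)C=C
F6 | step 5 | (4aS,5R,6R)-6-({[tert-butyl(dimethyl)silyl]oxy}methyl)-5-hydroxy-6-methyl-3,4,4a,5,6,9-hexahydro-2H-benzo[7]annulen-2-one | O=C1C=C2CC=C[C@](C)(CO[Si](C)(C)C(C)(C)C)[C@H](O)[C@H]2CC1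
F7 | step 5 | methanesulfonate of F6 | O=C1C=C2CC=C[C@](C)(CO[Si](C)(C)C(C)(C)C)[C@H](OS(C)(=O)=O)[C@H]2CC1
F8 | step 5 | lithium enolate of the C2-methylated cis-fused ketone from F7 | [Li]OC1=C[C@@]2(C)CC=C[C@](C)(CO[Si](C)(C)C(C)(C)C)[C@H](OS(C)(=O)=O)[C@H]2CC1
F9 | step 5 | 9-oxo regioisomer of 16 (C11 is CH2), 6-({[tert-butyl(dimethyl)silyl]oxy}methyl)-2,6-dimethyltricyclo[5.4.0.0^2,8]undec-4-en-9-one | CC(C)(C)[Si](C)(C)OC[C@]1(C)[C@@H]2[C@H]3CCC(=O)[C@@H]2[C@@]3(C)CC=C1
F10 | step 5 | 6-({[tert-butyl(dimethyl)silyl]oxy}methyl)-2,6-dimethyltricyclo[5.4.0.0^2,8]undeca-4,10-dien-9-one | CC(C)(C)[Si](C)(C)OC[C@]1(C)[C@@H]2[C@H]3C=CC(=O)[C@@H]2[C@@]3(C)CC=C1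
F11 | step 5 | 6-({[tert-butyl(dimethyl)silyl]oxy}methyl)-2,6,9-trimethyltricyclo[5.4.0.0^2,8]undeca-4,10-dien-9-ol, either C9 epimer | CC(C)(C)[Si](C)(C)OC[C@]1(C)[C@@H]2[C@H]3C=CC(C)(O)[C@@H]2[C@@]3(C)CC=C1
F12 | step 13 | 6-({[tert-butyl(dimethyl)silyl]oxy}methyl)-2,6,9-trimethyltricyclo[5.4.0.0^2,8]undec-9-ene-5,11-dione | CC(C)(C)[Si](C)(C)OC[C@]1(C)[C@@H]2[C@H]3C(=O)C=C(C)[C@@H]2[C@@]3(C)CCC1=O
F13 | step 13 | 6-(hydroxymethyl)-2,6,9-trimethyltricyclo[5.4.0.0^2,8]undec-9-ene-5,11-dione | OC[C@]1(C)[C@@H]2[C@H]3C(=O)C=C(C)[C@@H]2[C@@]3(C)CCC1=O
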